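4 questions come down to one comparison of two times: the time you give a flask, and the time its E needs to fall to half of the charge.

| setting | south-east | north | east | Monday's | Saturday's |
|---|---|---|---|---|---|
| E | 13 mM | 30 mM | 20 mM | 20 mM | 20 mM |
| G | 0.60 mM | 0.60 mM | 0.30 mM | 0.60 mM | 0.60 mM |
| temperature | 75 °C | 92 °C | 75 °C | 80 °C | 105 °C |
| remark | run made earlier | run made earlier | run made earlier |  |  |
| time |  |  |  | 12 min | 12 min |

| run | time / min | L / % | E / % | J / % | Z / % | D / % |
|---|---|---|---|---|---|---|
| south-east | 2.00 | 0.3 | 99.6 | 0 | 0 | 0 |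
| south-east | 4.00 | 0.6 | 99.4 | 0.6 | 0 | 0.7 |
| south-east | 6.00 | 1.2 | 98.0 | 0 | 0 | 0.1 |
| south-east | 8.00 | 1.1 | 98.1 | 0 | 1.0 | 0.1 |
| south-east | 10.0 | 1.1 | 97.6 | 0.1 | 0.5 | 0 |
| south-east | 12.0 | 2.9 | 95.3 | 0.2 | 0.9 | 0 |
| north | 0.500 | 0 | 99.7 | 0 | 0.1 | 0.4 |
| north | 0.833 | 0.8 | 100.0 | 0.8 | 1.2 | 0.1 |
| north | 1.33 | 0.2 | 98.8 | 0.3 | 0.2 | 0.4 |
| north | 2.00 | 1.3 | 99.0 | 0 | 0 | 0.8 |
| north | 4.00 | 2.9 | 96.7 | 0.3 | 0.8 | 0.1 |
| north | 6.00 | 6.0 | 93.4 | 0 | 0 | 0 |
| east | 1.00 | 0 | 100.2 | 0.5 | 0 | 0 |
| east | 3.00 | 0.2 | 99.4 | 0 | 0 | 0 |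
| east | 6.00 | 0 | 99.5 | 0 | 0 | 0.9 |
| east | 8.00 | 0.2 | 99.3 | 0.4 | 0.2 | 0.3 |
| east | 12.0 | 1.3 | 97.8 | 0 | 0 | 0.5 |

(standard deviation of a reading: 0.5 percentage points)

* which of these there is most of at the end, counted by the E in it, Monday's (L / Z / E / J / D)
* which of these there is most of at the end, counted by the E in it, Saturday's (L / Z / E / J / D)
* amount of the one of these that there is most of at the end, in percent of the E charged, Monday's
* amount of the one of these that there is most of at the end, in percent of the E charged, Saturday's



Past that point L can read above E at that same moment, provided little of it has gone on to J; in the earlier runs J reads no higher than 0.8%, but those runs turned over little E. This is my own reckoning. In the north run L climbs faster late than early, an induction period, so I take its latest step as the pace: 0.0155 /min of the charged E. At 6.00 min, L reads 5.00 times higher in the north run than in the south-east run; these runs differ in the E charged as well as in temperature, and as a rough estimate I put the whole ratio on temperature. Spread evenly over the degrees between them, that ratio multiplies the pace by 3.42 for Saturday's.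

Saturday's then gets 9.42 min. This is its crossing time, the time in which a steady pace takes half of the charged E. That is shorter than the 12 min given, so I expect L to lead, with E near 36.3%. Monday's crossing time, 100 min, is longer than 12 min, so E leads there. All of this rests on readings with their scatter.

The forecast says E at 95.5% for Monday's and E at 62% for Saturday's, calling the latter “this is a long extrapolation”. On Saturday's leader it differs from my reckoning.

Monday's gives E at 93.6%. Saturday's gives L at 50.1%, with E at 44.6%.

    E + Q → Z (k = 1.30 /M/s, Ea = 37.0 kJ/mol)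
    Z ⇌ D (K = 0.620, k = 0.430 /s, Ea = 87.0 kJ/mol, ΔH = −24.0 kJ/mol)
    D → Q + L (k = 0.0600 /s, Ea = 95.0 kJ/mol)
    G ⇌ Q (K = 18.0, k = 8.10 × 10⁻⁴ /s, Ea = 104 kJ/mol, ΔH = 28.0 kJ/mol)
    Q + L → Q + J (k = 0.100 /M/s, Ea = 80.0 kJ/mol)
    (constants at 80 °C)

With a crossing time of 9.42 min I expected Saturday's E under half of the charge at 12 min, and so it stood, though above my figure. Temperature carried it there: without the difference in temperature, E ends at 93.6% instead of 44.6%. Saturday's flask left until 5.0 min stops short of 9.42 min, so the pace gives E near 73.5% and E still leading. It holds 78.5% E, and E leads.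

The readings were generated by integration with constants of no real substance, and the scatter is random.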